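**Retrosynthetic overview**
- Target 29 ← methyl ester 28 (saponification) ← C6 methylation of the 6-methoxy-1,2-dioxane 26 ← oxa-Michael closure (O2–C3) of hydroperoxy ketal 25 ← keto enoate 24.
- 24 ← dithiane 20 by desilylation, oxidation, Wittig olefination (C2=C3) and unmasking of the C6 carbonyl.
- Feature used: C6, the quaternary peroxide-bearing carbon of the 1,2-dioxane ring (O1–O2–C3–C4–C5–C6), carries two methylenes (ring C5 and side-chain C7), each next to a methyl stereocentre (C4, C8) of the same (R)-3-hydroxy-2-methylpropanoate lineage. At the ketone level C6 is therefore an acyl dianion: 20 ← 1,3-dithiane 16 + iodide 4 (C3–C5) + iodide 15 (C7–C14), forming C5–C6 and C6–C7 in one flask.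
- 15 ← alkyne 7 (Zr-catalysed methylalumination, Negishi coupling with vinyl iodide 10 from alkyne 8); 4 ← hydroxy ester 1; 7 ← bromo alcohol 5, which is 1 with OH turned into Br and the ester reduced.
- Ring order: the 1,2-dioxane is the only ring built and it is built last (O1–C6 in step 15, O2–C3 in step 16); the dithiane is a temporary ring and the phenyl ring is bought.

Key step: step 10

Assumption: atoms are numbered along the acid chain (C1 = CO2H, C3 and C6 = ring carbons on O2 and O1, C14 = benzylic CH2); the ketal carbon C6 of 25 and 26 forms as a mixture of epimers that converges in step 17 and is drawn without a descriptor.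

**Route**

Step 1
Reactants: 1 methyl (R)-3-hydroxy-2-methylpropanoate
Product: 2 methyl (R)-3-[(tert-butyldimethylsilyl)oxy]-2-methylpropanoate
Conditions: TBSCl, imidazole, DMF, 0 °C to rt
Reagents that add atoms: tert-butyldimethylsilyl chloride, C[Si](C)(Cl)C(C)(C)C
Why: Imidazole-promoted silyl ether formation at the primary hydroxyl is a standard protection and leaves the α-stereocentre of the ester untouched.

Step 2
Reactants: 2 methyl (R)-3-[(tert-butyldimethylsilyl)oxy]-2-methylpropanoate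
Product: 3 (S)-3-[(tert-butyldimethylsilyl)oxy]-2-methylpropan-1-ol
Conditions: i-Bu2AlH (2.2 equiv), CH2Cl2, −78 to 0 °C
Reagents that add atoms: none
Why: Hydride reduction of the ester to the primary alcohol with i-Bu2AlH should proceed without epimerisation, the descriptor changing from R to S only through the change in priorities.

Step 3
Reactants: 3 (S)-3-[(tert-butyldimethylsilyl)oxy]-2-methylpropan-1-ol
Product: 4 (R)-tert-butyl(3-iodo-2-methylpropoxy)dimethylsilane
Conditions: PPh3, I2, imidazole, CH2Cl2, 0 °C to rt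
Reagents that add atoms: iodine, II
Why: Appel-type iodination displaces the activated primary oxygen by iodide in an SN2 reaction at CH2, so the neighbouring methyl stereocentre is not involved.

Step 4
Reactants: 5 (S)-3-bromo-2-methylpropan-1-ol
Product: 6 (S)-(3-bromo-2-methylpropoxy)(tert-butyl)dimethylsilane
Conditions: TBSCl, imidazole, DMF, 0 °C to rt
Reagents that add atoms: tert-butyldimethylsilyl chloride, C[Si](C)(Cl)C(C)(C)C
Why: Silyl protection of the primary alcohol prevents alkoxide formation and oxetane closure in the following acetylide alkylation.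

Step 5
Reactants: 6 (S)-(3-bromo-2-methylpropoxy)(tert-butyl)dimethylsilane
Product: 7 (R)-tert-butyldimethyl[(2-methylpent-4-yn-1-yl)oxy]silane
Conditions: LiC≡CH·H2NCH2CH2NH2, DMSO, 0 °C to rt
Reagents that add atoms: lithium acetylide–ethylenediamine complex, [Li]C#C.NCCN
Why: SN2 alkylation of lithium acetylide at the primary bromide in DMSO forms the C9–C10 bond one carbon away from the stereocentre, which is therefore retained.

Step 6
Reactants: 8 but-2-yn-1-ylbenzene
Product: 10 (E)-(3-iodobut-2-en-1-yl)benzene, via alkenylzirconocene chloride 9 (not isolated)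
Conditions: Cp2Zr(H)Cl (1.5 equiv), THF, rt to 45 °C; then I2, 0 °C
Reagents that add atoms: iodine, II
Why: Syn-hydrozirconation, equilibrated by the slight excess of Cp2Zr(H)Cl, should place zirconium on the less hindered methyl-bearing alkyne carbon, and iodinolysis with retention then gives the E-iodide with iodine cis to H.

Step 7
Reactants: 7 (R)-tert-butyldimethyl[(2-methylpent-4-yn-1-yl)oxy]silane; 10 (E)-(3-iodobut-2-en-1-yl)benzene
Product: 13 tert-butyldimethyl{[(2R,4E,6E)-2,4,6-trimethyl-8-phenylocta-4,6-dien-1-yl]oxy}silane, via alkenyldimethylalane 11 (not isolated), via alkenylzinc chloride 12 (not isolated)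
Conditions: AlMe3 (2.5 equiv), Cp2ZrCl2 (0.25 equiv), CH2Cl2, 0 °C to rt; evaporate volatiles; ZnCl2 (1.0 equiv), 10, Pd(PPh3)4 (5 mol %), THF, rt
Reagents that add atoms: trimethylaluminium, C[Al](C)C
Why: Zr-catalysed syn-methylalumination puts methyl on the internal carbon C10 and aluminium on C11, and Negishi coupling after transmetalation to zinc proceeds with retention at both alkenyl carbons, fixing the 10E,12E diene.

Step 8
Reactants: 13 tert-butyldimethyl{[(2R,4E,6E)-2,4,6-trimethyl-8-phenylocta-4,6-dien-1-yl]oxy}silane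
Product: 14 (2R,4E,6E)-2,4,6-trimethyl-8-phenylocta-4,6-dien-1-ol
Conditions: Bu4NF, THF, 0 °C to rt
Reagents that add atoms: none
Why: Fluoride-induced desilylation frees the primary alcohol under conditions to which the diene is inert.

Step 9
Reactants: 14 (2R,4E,6E)-2,4,6-trimethyl-8-phenylocta-4,6-dien-1-ol
Product: 15 [(2E,4E,7R)-8-iodo-3,5,7-trimethylocta-2,4-dien-1-yl]benzene
Conditions: PPh3, I2, imidazole, CH2Cl2, 0 °C (I2 premixed with PPh3 and imidazole before 14 is added)
Reagents that add atoms: iodine, II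
Why: Appel-type iodination at the primary carbon C7 should leave the C8 stereocentre and the diene untouched because no free iodine is present once the phosphonium reagent is preformed.

Step 10
Reactants: 16 1,3-dithiane; 4 (R)-tert-butyl(3-iodo-2-methylpropoxy)dimethylsilane; 15 [(2E,4E,7R)-8-iodo-3,5,7-trimethylocta-2,4-dien-1-yl]benzene
Product: 20 2-[(2S)-3-[(tert-butyldimethylsilyl)oxy]-2-methylpropyl]-2-[(2R,4E,6E)-2,4,6-trimethyl-8-phenylocta-4,6-dien-1-yl]-1,3-dithiane, via 2-lithio-1,3-dithiane 17 (not isolated), via monoalkyl dithiane 18 (not isolated), via lithiated monoalkyl dithiane 19 (not isolated)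
Conditions: 16, n-BuLi, THF, −30 °C; 4, −30 to 0 °C; then t-BuLi, HMPA, −78 °C; 15, −78 to −20 °C
Reagents that add atoms: none
Why: Deprotonation of 1,3-dithiane at C2 gives the sulfur-stabilised carbanion 17, which displaces iodide from C5 of 4 by SN2; the resulting 2-alkyl dithiane 18 is metalated again at the same carbon and the tertiary carbanion 19 displaces iodide from C7 of 15, so that C5–C6 and C6–C7 form in one flask on the masked C6 ketone. The closest known reaction type is the Corey–Seebach sequential bis-alkylation of 1,3-dithiane with primary iodides. No ring of the target is closed and no stereocentre is created; C4 and C8 lie β to the reacting carbons and are carried unchanged from 1 and 5. The step needs substitution to win over E2 at two β-branched iodides and over proton abstraction from the doubly activated C14 methylene of 15; iodide leaving groups, HMPA-separated ion pairs at −78 °C and the order of addition (the smaller electrophile 4 on the less hindered anion, the diene iodide 15 last and cold) are meant to secure this. Iodine–lithium exchange at 15 is avoided by using no more t-BuLi than is needed to metalate 18.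

Step 11
Reactants: 20 2-[(2S)-3-[(tert-butyldimethylsilyl)oxy]-2-methylpropyl]-2-[(2R,4E,6E)-2,4,6-trimethyl-8-phenylocta-4,6-dien-1-yl]-1,3-dithiane
Product: 21 (2S)-2-methyl-3-{2-[(2R,4E,6E)-2,4,6-trimethyl-8-phenylocta-4,6-dien-1-yl]-1,3-dithian-2-yl}propan-1-ol
Conditions: Bu4NF, THF, 0 °C to rt
Reagents that add atoms: none
Why: Fluoride desilylation liberates the C3 alcohol; dithiane and diene are stable to fluoride.

Step 12
Reactants: 21 (2S)-2-methyl-3-{2-[(2R,4E,6E)-2,4,6-trimethyl-8-phenylocta-4,6-dien-1-yl]-1,3-dithian-2-yl}propan-1-ol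
Product: 22 (2S)-2-methyl-3-{2-[(2R,4E,6E)-2,4,6-trimethyl-8-phenylocta-4,6-dien-1-yl]-1,3-dithian-2-yl}propanal
Conditions: SO3·pyridine, DMSO, i-Pr2NEt, CH2Cl2, 0 °C
Reagents that add atoms: none
Why: Parikh–Doering oxidation (activated DMSO) gives the aldehyde without attacking the dithiane sulfur atoms, which hypervalent iodine oxidants would cleave, and is mild enough to keep the α-stereocentre C4.

Step 13
Reactants: 22 (2S)-2-methyl-3-{2-[(2R,4E,6E)-2,4,6-trimethyl-8-phenylocta-4,6-dien-1-yl]-1,3-dithian-2-yl}propanal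
Product: 23 methyl (2E,4S)-4-methyl-5-{2-[(2R,4E,6E)-2,4,6-trimethyl-8-phenylocta-4,6-dien-1-yl]-1,3-dithian-2-yl}pent-2-enoate
Conditions: Ph3P=CHCO2Me, CH2Cl2, rt
Reagents that add atoms: methyl (triphenylphosphoranylidene)acetate, COC(=O)C=P(c1ccccc1)(c1ccccc1)c1ccccc1
Why: Wittig olefination with the stabilised ylide should give the E-enoate under neutral conditions that do not epimerise C4.

Step 14
Reactants: 23 methyl (2E,4S)-4-methyl-5-{2-[(2R,4E,6E)-2,4,6-trimethyl-8-phenylocta-4,6-dien-1-yl]-1,3-dithian-2-yl}pent-2-enoate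
Product: 24 methyl (2E,4S,8R,10E,12E)-4,8,10,12-tetramethyl-6-oxo-14-phenyltetradeca-2,10,12-trienoate
Conditions: MeI, CaCO3, MeCN/H2O (9:1), 45 °C
Reagents that add atoms: water, O
Why: Alkylative dithiane hydrolysis (S-methylation, then attack of water on the thionium ion) unmasks the C6 ketone with an electrophile too weak to touch the diene or the enoate.

Step 15
Reactants: 24 methyl (2E,4S,8R,10E,12E)-4,8,10,12-tetramethyl-6-oxo-14-phenyltetradeca-2,10,12-trienoate
Product: 25 methyl (2E,4S,8R,10E,12E)-6-hydroperoxy-6-methoxy-4,8,10,12-tetramethyl-14-phenyltetradeca-2,10,12-trienoate (C6 epimers)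
Conditions: urea·H2O2, Sc(OTf)3 (cat.), MeOH, rt
Reagents that add atoms: hydrogen peroxide (as its urea adduct), OO; methanol, CO
Why: Lewis acid-catalysed perketalisation adds methanol and H2O2 to the activated ketone to give the methoxy hydroperoxy ketal (O1–C6 bond), while enoate and diene do not react with unactivated H2O2.

Step 16
Reactants: 25 methyl (2E,4S,8R,10E,12E)-6-hydroperoxy-6-methoxy-4,8,10,12-tetramethyl-14-phenyltetradeca-2,10,12-trienoate
Product: 26 methyl 2-[(3R,4S)-6-methoxy-4-methyl-6-[(2R,4E,6E)-2,4,6-trimethyl-8-phenylocta-4,6-dien-1-yl]-1,2-dioxan-3-yl]acetate (C6 epimers)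
Conditions: Et2NH, CF3CH2OH, rt
Reagents that add atoms: none
Why: Amine-mediated 6-exo-trig intramolecular oxa-Michael addition of the hydroperoxide to the E-enoate closes the 1,2-dioxane (O2–C3), and a chair transition state with the C4 methyl and the acceptor arm both equatorial should set C3 trans to C4 (3R).

Step 17
Reactants: 26 methyl 2-[(3R,4S)-6-methoxy-4-methyl-6-[(2R,4E,6E)-2,4,6-trimethyl-8-phenylocta-4,6-dien-1-yl]-1,2-dioxan-3-yl]acetate
Product: 28 methyl 2-[(3R,4S,6R)-4,6-dimethyl-6-[(2R,4E,6E)-2,4,6-trimethyl-8-phenylocta-4,6-dien-1-yl]-1,2-dioxan-3-yl]acetate, via peroxycarbenium triflate 27 (not isolated)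
Conditions: AlMe3 (3 equiv), Me3SiOTf (1.2 equiv), CH2Cl2, −78 °C (26 premixed with AlMe3, Me3SiOTf added last)
Reagents that add atoms: trimethylaluminium, C[Al](C)C
Why: Proposed new method: Me3SiOTf should ionise the C6 methoxy group of either ketal epimer to the cyclic peroxycarbenium ion 27, which the AlMe3 already present should trap by methyl transfer along the axial trajectory of the half-chair in which the C3 and C4 substituents stay pseudo-equatorial, placing the new methyl axial and the C7 chain equatorial (6R); the closest known reaction types are the Lewis acid-mediated substitution of 3-alkoxy-1,2-dioxanes and 3-alkoxy-1,2-dioxolanes by allylsilanes and silyl ketene acetals through peroxycarbenium ions, and the AlMe3/Me3SiOTf axial C-methylation of cyclic O,O-acetals.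

Step 18
Reactants: 28 methyl 2-[(3R,4S,6R)-4,6-dimethyl-6-[(2R,4E,6E)-2,4,6-trimethyl-8-phenylocta-4,6-dien-1-yl]-1,2-dioxan-3-yl]acetate
Product: 29 2-[(3R,4S,6R)-4,6-dimethyl-6-[(2R,4E,6E)-2,4,6-trimethyl-8-phenylocta-4,6-dien-1-yl]-1,2-dioxan-3-yl]acetic acid
Conditions: LiOH, THF/H2O, 0 °C to rt; then 1 M HCl to pH 3
Reagents that add atoms: lithium hydroxide, [Li+].[OH-]
Why: Saponification of the methyl ester by acyl substitution should leave the dialkyl peroxide and the three ring stereocentres intact if kept cold and short, since the ring O–O bond is not electrophilic toward hydroxide.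

**Compound list**

1 | methyl (R)-3-hydroxy-2-methylpropanoate | C[C@H](CO)C(=O)OC | starting material
2 | methyl (R)-3-[(tert-butyldimethylsilyl)oxy]-2-methylpropanoate | C[C@H](CO[Si](C)(C)C(C)(C)C)C(=O)OC | intermediate
3 | (S)-3-[(tert-butyldimethylsilyl)oxy]-2-methylpropan-1-ol | C[C@H](CO[Si](C)(C)C(C)(C)C)CO | intermediate
4 | (R)-tert-butyl(3-iodo-2-methylpropoxy)dimethylsilane | IC[C@H](C)CO[Si](C)(C)C(C)(C)C | intermediate
5 | (S)-3-bromo-2-methylpropan-1-ol | BrC[C@@H](C)CO | starting material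
6 | (S)-(3-bromo-2-methylpropoxy)(tert-butyl)dimethylsilane | BrC[C@@H](C)CO[Si](C)(C)C(C)(C)C | intermediate
7 | (R)-tert-butyldimethyl[(2-methylpent-4-yn-1-yl)oxy]silane | C#CC[C@@H](C)CO[Si](C)(C)C(C)(C)C | intermediate
8 | but-2-yn-1-ylbenzene | CC#CCc1ccccc1 | starting material
9 | chloro[(2E)-4-phenylbut-2-en-2-yl]bis(cyclopentadienyl)zirconium | C/C(=C\Cc1ccccc1)[Zr](Cl)(C1C=CC=C1)C1C=CC=C1 | intermediate
10 | (E)-(3-iodobut-2-en-1-yl)benzene | C/C(I)=C\Cc1ccccc1 | intermediate
11 | [(1E,4R)-5-[(tert-butyldimethylsilyl)oxy]-2,4-dimethylpent-1-en-1-yl]dimethylaluminium | C[Al](C)/C=C(\C)C[C@@H](C)CO[Si](C)(C)C(C)(C)C | intermediate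
12 | [(1E,4R)-5-[(tert-butyldimethylsilyl)oxy]-2,4-dimethylpent-1-en-1-yl]zinc chloride | Cl[Zn]/C=C(\C)C[C@@H](C)CO[Si](C)(C)C(C)(C)C | intermediate
13 | tert-butyldimethyl{[(2R,4E,6E)-2,4,6-trimethyl-8-phenylocta-4,6-dien-1-yl]oxy}silane | CC(=C\Cc1ccccc1)/C=C(\C)C[C@@H](C)CO[Si](C)(C)C(C)(C)C | intermediate
14 | (2R,4E,6E)-2,4,6-trimethyl-8-phenylocta-4,6-dien-1-ol | CC(=C\Cc1ccccc1)/C=C(\C)C[C@@H](C)CO | intermediate
15 | [(2E,4E,7R)-8-iodo-3,5,7-trimethylocta-2,4-dien-1-yl]benzene | CC(=C\Cc1ccccc1)/C=C(\C)C[C@@H](C)CI | intermediate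
16 | 1,3-dithiane | C1CSCSC1 | starting material
17 | 2-lithio-1,3-dithiane | [Li]C1SCCCS1 | intermediate
18 | (S)-tert-butyl[3-(1,3-dithian-2-yl)-2-methylpropoxy]dimethylsilane | C[C@H](CO[Si](C)(C)C(C)(C)C)CC1SCCCS1 | intermediate
19 | (S)-tert-butyl[3-(2-lithio-1,3-dithian-2-yl)-2-methylpropoxy]dimethylsilane | C[C@H](CO[Si](C)(C)C(C)(C)C)CC1([Li])SCCCS1 | intermediate
20 | 2-[(2S)-3-[(tert-butyldimethylsilyl)oxy]-2-methylpropyl]-2-[(2R,4E,6E)-2,4,6-trimethyl-8-phenylocta-4,6-dien-1-yl]-1,3-dithiane | CC(=C\Cc1ccccc1)/C=C(\C)C[C@@H](C)CC1(C[C@H](C)CO[Si](C)(C)C(C)(C)C)SCCCS1 | intermediate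
21 | (2S)-2-methyl-3-{2-[(2R,4E,6E)-2,4,6-trimethyl-8-phenylocta-4,6-dien-1-yl]-1,3-dithian-2-yl}propan-1-ol | CC(=C\Cc1ccccc1)/C=C(\C)C[C@@H](C)CC1(C[C@H](C)CO)SCCCS1 | intermediate
22 | (2S)-2-methyl-3-{2-[(2R,4E,6E)-2,4,6-trimethyl-8-phenylocta-4,6-dien-1-yl]-1,3-dithian-2-yl}propanal | CC(=C\Cc1ccccc1)/C=C(\C)C[C@@H](C)CC1(C[C@H](C)C=O)SCCCS1 | intermediate
23 | methyl (2E,4S)-4-methyl-5-{2-[(2R,4E,6E)-2,4,6-trimethyl-8-phenylocta-4,6-dien-1-yl]-1,3-dithian-2-yl}pent-2-enoate | CC(=C\Cc1ccccc1)/C=C(\C)C[C@@H](C)CC1(C[C@H](C)/C=C/C(=O)OC)SCCCS1 | intermediate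
24 | methyl (2E,4S,8R,10E,12E)-4,8,10,12-tetramethyl-6-oxo-14-phenyltetradeca-2,10,12-trienoate | CC(=C\Cc1ccccc1)/C=C(\C)C[C@@H](C)CC(=O)C[C@H](C)/C=C/C(=O)OC | intermediate
25 | methyl (2E,4S,8R,10E,12E)-6-hydroperoxy-6-methoxy-4,8,10,12-tetramethyl-14-phenyltetradeca-2,10,12-trienoate (C6 epimers) | CC(=C\Cc1ccccc1)/C=C(\C)C[C@@H](C)CC(OC)(OO)C[C@H](C)/C=C/C(=O)OC | intermediate
26 | methyl 2-[(3R,4S)-6-methoxy-4-methyl-6-[(2R,4E,6E)-2,4,6-trimethyl-8-phenylocta-4,6-dien-1-yl]-1,2-dioxan-3-yl]acetate (C6 epimers) | CC(=C\Cc1ccccc1)/C=C(\C)C[C@@H](C)CC1(OC)C[C@H](C)[C@@H](CC(=O)OC)OO1 | intermediate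
27 | (3R,4S)-3-(2-methoxy-2-oxoethyl)-4-methyl-6-[(2R,4E,6E)-2,4,6-trimethyl-8-phenylocta-4,6-dien-1-yl]-4,5-dihydro-3H-1,2-dioxin-1-ium trifluoromethanesulfonate | CC(=C\Cc1ccccc1)/C=C(\C)C[C@@H](C)CC1=[O+]O[C@H](CC(=O)OC)[C@@H](C)C1.[O-]S(=O)(=O)C(F)(F)F | intermediate
28 | methyl 2-[(3R,4S,6R)-4,6-dimethyl-6-[(2R,4E,6E)-2,4,6-trimethyl-8-phenylocta-4,6-dien-1-yl]-1,2-dioxan-3-yl]acetate | CC(=C\Cc1ccccc1)/C=C(\C)C[C@@H](C)C[C@]1(C)C[C@H](C)[C@@H](CC(=O)OC)OO1 | intermediate
29 | 2-[(3R,4S,6R)-4,6-dimethyl-6-[(2R,4E,6E)-2,4,6-trimethyl-8-phenylocta-4,6-dien-1-yl]-1,2-dioxan-3-yl]acetic acid | CC(=C\Cc1ccccc1)/C=C(\C)C[C@@H](C)C[C@]1(C)C[C@H](C)[C@@H](CC(=O)O)OO1 | target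

**Step count**
Total: 18 steps. Longest linear sequence: 14 steps (5 → 29 through steps 4, 5, 7, 8, 9 and 10–18).

**Steps most likely to fail**

1. Step 17 (proposed new method). The peroxycarbenium ion may be captured intramolecularly by the C10=C11 alkene (Prins-type ring formation), may fragment by O–O heterolysis with 1,2-shift (Hock/Criegee-type), or the peroxide may be reduced by AlMe3 before methyl transfer; facial selectivity at C6 may also erode.
Fallback with known chemistry, setting out from 24 and returning at 28: the C6 methyl is introduced as a nucleophile at the ketone stage. MeLi/CeCl3 (THF, −78 °C, cold acetic acid quench) should add to the ketone of 24 in preference to the enoate and give methyl (2E,4S,8R,10E,12E)-6-hydroxy-4,6,8,10,12-pentamethyl-14-phenyltetradeca-2,10,12-trienoate F1 as both C6 epimers. Acid-catalysed perhydrolysis of the tertiary alcohol (50% H2O2 in large excess, cat. H2SO4, Et2O, 0 °C) should convert it into methyl (2E,4S,8R,10E,12E)-6-hydroperoxy-4,6,8,10,12-pentamethyl-14-phenyltetradeca-2,10,12-trienoate F2; the excess of H2O2 is meant to intercept the tertiary cation before the C10=C11 alkene does. Et2NH in CF3CH2OH then closes the ring by the oxa-Michael addition of step 16 to give 28 together with its C6 epimer methyl 2-[(3R,4S,6S)-4,6-dimethyl-6-[(2R,4E,6E)-2,4,6-trimethyl-8-phenylocta-4,6-dien-1-yl]-1,2-dioxan-3-yl]acetate F3, to be separated by chromatography. The price is loss of control at C6.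

2. Step 10 (key step). The second alkylation may stall because the hindered tertiary carbanion 19 acts as a base (proton abstraction at the C14 methylene of 15, or E2 at the β-branched iodide) instead of as a nucleophile, leaving 18 and destroying 15.
Fallback, setting out from 4 and 15 and returning at 24: the far less basic anion of p-toluenesulfonylmethyl isocyanide serves as the C6 linchpin (van Leusen ketone synthesis). Alkylation with 4 (NaH, DMSO/Et2O) should give tert-butyl{[(2S)-4-isocyano-2-methyl-4-(4-methylbenzenesulfonyl)butyl]oxy}dimethylsilane F4, and a second alkylation with 15 (NaH, DMSO) the dialkylated isocyanide tert-butyl{[(2S,6R,8E,10E)-4-isocyano-2,6,8,10-tetramethyl-4-(4-methylbenzenesulfonyl)-12-phenyldodeca-8,10-dien-1-yl]oxy}dimethylsilane F5. Brief acid hydrolysis (conc. HCl, Et2O, 0 °C) unmasks the ketone and removes the silyl group to give (2S,6R,8E,10E)-1-hydroxy-2,6,8,10-tetramethyl-12-phenyldodeca-8,10-dien-4-one F6. Parikh–Doering oxidation gives (2S,6R,8E,10E)-2,6,8,10-tetramethyl-4-oxo-12-phenyldodeca-8,10-dienal F7, and Wittig olefination with Ph3P=CHCO2Me gives 24.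

3. Step 6. Regiochemical leakage in the hydrozirconation (zirconium on the benzyl-bearing carbon) would give an isomeric vinyl iodide that is hard to separate and would carry a wrongly placed methyl group through the whole tail.
Fallback, setting out from the alkenylzinc 12 (made from 7 as in step 7) and returning at 13: the C12=C13 alkene is built from a 1,1-dibromoalkene. Phenylacetaldehyde with CBr4/PPh3 gives (3,3-dibromoprop-2-en-1-yl)benzene F8. Trans-selective mono-coupling of 12 with F8 (PdCl2(DPEphos) cat., THF), in which the bromine trans to the benzyl group reacts first, should give tert-butyl{[(2R,4E,6Z)-6-bromo-2,4-dimethyl-8-phenylocta-4,6-dien-1-yl]oxy}dimethylsilane F9. Methylation of the remaining bromide with Me2Zn and Pd(P(t-Bu)3)2 (cat.), with retention, gives 13 with the methyl position fixed by construction.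

**Further compounds**

F1 | step 17 | methyl (2E,4S,8R,10E,12E)-6-hydroxy-4,6,8,10,12-pentamethyl-14-phenyltetradeca-2,10,12-trienoate (C6 epimers) | CC(=C\Cc1ccccc1)/C=C(\C)C[C@@H](C)CC(C)(O)C[C@H](C)/C=C/C(=O)OC
F2 | step 17 | methyl (2E,4S,8R,10E,12E)-6-hydroperoxy-4,6,8,10,12-pentamethyl-14-phenyltetradeca-2,10,12-trienoate (C6 epimers) | CC(=C\Cc1ccccc1)/C=C(\C)C[C@@H](C)CC(C)(OO)C[C@H](C)/C=C/C(=O)OC
F3 | step 17 | methyl 2-[(3R,4S,6S)-4,6-dimethyl-6-[(2R,4E,6E)-2,4,6-trimethyl-8-phenylocta-4,6-dien-1-yl]-1,2-dioxan-3-yl]acetate | CC(=C\Cc1ccccc1)/C=C(\C)C[C@@H](C)C[C@@]1(C)C[C@H](C)[C@@H](CC(=O)OC)OO1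
F4 | step 10 | tert-butyl{[(2S)-4-isocyano-2-methyl-4-(4-methylbenzenesulfonyl)butyl]oxy}dimethylsilane (epimers at the isocyanide carbon) | Cc1ccc(cc1)S(=O)(=O)C([N+]#[C-])C[C@H](C)CO[Si](C)(C)C(C)(C)C
F5 | step 10 | tert-butyl{[(2S,6R,8E,10E)-4-isocyano-2,6,8,10-tetramethyl-4-(4-methylbenzenesulfonyl)-12-phenyldodeca-8,10-dien-1-yl]oxy}dimethylsilane | CC(=C\Cc1ccccc1)/C=C(\C)C[C@@H](C)CC([N+]#[C-])(C[C@H](C)CO[Si](C)(C)C(C)(C)C)S(=O)(=O)c1ccc(C)cc1
F6 | step 10 | (2S,6R,8E,10E)-1-hydroxy-2,6,8,10-tetramethyl-12-phenyldodeca-8,10-dien-4-one | CC(=C\Cc1ccccc1)/C=C(\C)C[C@@H](C)CC(=O)C[C@H](C)CO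
F7 | step 10 | (2S,6R,8E,10E)-2,6,8,10-tetramethyl-4-oxo-12-phenyldodeca-8,10-dienal | CC(=C\Cc1ccccc1)/C=C(\C)C[C@@H](C)CC(=O)C[C@H](C)C=O
F8 | step 6 | (3,3-dibromoprop-2-en-1-yl)benzene | BrC(Br)=CCc1ccccc1
F9 | step 6 | tert-butyl{[(2R,4E,6Z)-6-bromo-2,4-dimethyl-8-phenylocta-4,6-dien-1-yl]oxy}dimethylsilane | BrC(=C\Cc1ccccc1)/C=C(\C)C[C@@H](C)CO[Si](C)(C)C(C)(C)C
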